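Ring A' of the flavan half (primed atoms; O7' and C8' are bonded to ketal C2 and to C3) is assembled by a photochemical Danheiser benzannulation. A 5-aryl-4-bromo-2-furyl diazo ketone and an (S)-siloxyalkyne bearing the protected benzylic alcohol give, in one operation, a benzofuran-4-ol. The step exploits the pentasubstituted phloroglucinol ring A', fused to the furan at C7'–C8' and to the pyran at C4a'–C8a' with hydrogen only on C6'. It leaves O–C8a' free, O–C5' silylated and the C4'–C2' chain on C4a'. Mitsunobu flavan closure, introduction of the ring A aroyl group at the brominated C3 and oxa-Michael ketalisation complete the target.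

Key step: step 8

Remarks on the chemistry (one line each):
- Chromanone atoms are unprimed, flavan atoms primed; the target is (2S,3S,2'R) with a cis-fused ketal (2-aryl and 3-H on the same face).
- In ring A' the lone hydrogen (C6') lies between the oxygens on C5' and C7'; the two oxygens that must be told apart, on C5' and C8a', flank C4a'.
- Besides the three C–C bonds made after the ketene stage (C4a'–C8a', C5'–C6', C8a'–C8'), the Wolff shift itself joins C6' to C7'.
- A bromine is carried on furan C4 (future C3) as a spectator of the key step, because electrophilic acylation of a C3–H benzofuran would compete with the strongly activated C6'–H position.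
- The siloxyalkyne is made by oxidising a terminal acetylide, because a γ-hydroxy ester precursor would lactonise.
- Assumption: the remote C2' centre does not bias the sense of ketal closure, so both cis-fused ketals are expected in step 16; they are diastereomers and are taken to be separable by preparative HPLC, and because the closure is reversible the unwanted (2R,3R,2'R) isomer can be put through the same conditions again.

Step 1
Reactants: 1 4,5-dibromofuran-2-carboxylic acid; 2 [4-(benzyloxy)phenyl]boronic acid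
Product: 3 5-[4-(benzyloxy)phenyl]-4-bromofuran-2-carboxylic acid
Conditions: Pd(PPh3)4 (3 mol%), Na2CO3, DME/H2O, 80 °C; then HCl (aq)
Reagents that add atoms: none
Why: Suzuki–Miyaura coupling in which zerovalent palladium is expected to insert faster into the C5–Br bond next to the ring oxygen than into C4–Br, so that one aryl group enters and the C4 bromine is kept.

Step 2
Reactants: 3 5-[4-(benzyloxy)phenyl]-4-bromofuran-2-carboxylic acid
Product: 5 1-{5-[4-(benzyloxy)phenyl]-4-bromofuran-2-yl}-2-diazoethan-1-one, via acid chloride 4 (not isolated)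
Conditions: (COCl)2, DMF (cat.), CH2Cl2, 0 → 25 °C; then Me3SiCHN2 (2.2 equiv), THF/MeCN, 0 °C
Reagents that add atoms: trimethylsilyldiazomethane C[Si](C)(C)C=[N+]=[N-]
Why: Acylation of a diazoalkane by an acid chloride (first stage of an Arndt–Eistert sequence), the silyl group leaving as the chlorosilane, should give the diazomethyl ketone without use of diazomethane.

Step 3
Reactants: 6 pent-4-ynoic acid
Product: 7 N-methoxy-N-methylpent-4-ynamide
Conditions: MeNHOMe·HCl, EDC·HCl, Et3N, 4-(dimethylamino)pyridine (cat.), CH2Cl2, 0 → 25 °C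
Reagents that add atoms: N,O-dimethylhydroxylamine hydrochloride CNOC.Cl
Why: Carbodiimide-mediated amide coupling should give the Weinreb amide, the alkyne being inert.

Step 4
Reactants: 7 N-methoxy-N-methylpent-4-ynamide; 8 1-(benzyloxy)-4-bromobenzene
Product: 10 1-[4-(benzyloxy)phenyl]pent-4-yn-1-one, via Grignard reagent 9 (not isolated)
Conditions: Mg, THF, 40 °C; then 7, THF, −20 °C; then HCl (aq, 1 M)
Reagents that add atoms: none
Why: Weinreb ketone synthesis, in which the chelated tetrahedral adduct stops at the ketone stage and addition at −20 °C should outrun deprotonation of the alkyne C–H by the aryl Grignard reagent.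

Step 5
Reactants: 10 1-[4-(benzyloxy)phenyl]pent-4-yn-1-one
Product: 11 (1S)-1-[4-(benzyloxy)phenyl]pent-4-yn-1-ol
Conditions: (R)-1-methyl-3,3-diphenyltetrahydro-1H,3H-pyrrolo[1,2-c][1,3,2]oxazaborole ((R)-Me-CBS, 10 mol%), BH3·SMe2 (0.7 equiv), THF, −20 °C; then MeOH; NH4Cl (aq)
Reagents that add atoms: none
Why: Corey–Bakshi–Shibata reduction, in which the (R)-catalyst binds the ketone with the aryl group as the large substituent and delivers hydride to the face that gives the (S)-carbinol (the sense known for acetophenone), while at this temperature the ketone should be reduced before the alkyne is hydroborated.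

Step 6
Reactants: 11 (1S)-1-[4-(benzyloxy)phenyl]pent-4-yn-1-ol
Product: 12 {[(1S)-1-[4-(benzyloxy)phenyl]pent-4-yn-1-yl]oxy}triethylsilane
Conditions: Et3SiCl, imidazole, DMF, 0 → 25 °C
Reagents that add atoms: chlorotriethylsilane CC[Si](Cl)(CC)CC
Why: Imidazole-promoted silylation of a secondary alcohol masks the carbinol, which would otherwise trap the ketene of step 8, as an ether that mild acid removes later without touching an aryl silyl ether.

Step 7
Reactants: 12 {[(1S)-1-[4-(benzyloxy)phenyl]pent-4-yn-1-yl]oxy}triethylsilane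
Product: 15 {[(5S)-5-[4-(benzyloxy)phenyl]-5-(triethylsilyloxy)pent-1-yn-1-yl]oxy}tri(propan-2-yl)silane, via lithium acetylide 13 (not isolated), via lithium ynolate 14 (not isolated)
Conditions: LiN(SiMe3)2 (2.1 equiv), t-BuOOH (1.05 equiv), THF, −78 → 0 °C; then i-Pr3SiOTf, −78 → 0 °C; then H2O
Reagents that add atoms: tert-butyl hydroperoxide CC(C)(C)OO; triisopropylsilyl trifluoromethanesulfonate CC(C)[Si](C(C)C)(C(C)C)OS(=O)(=O)C(F)(F)F
Why: Oxidation of the lithium acetylide by lithium tert-butyl peroxide should give the ynolate, which the bulky silyl triflate silylates on oxygen to the siloxyalkyne, while the amide base leaves the benzylic silyl ether and its stereocentre alone.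

Step 8
Reactants: 5 1-{5-[4-(benzyloxy)phenyl]-4-bromofuran-2-yl}-2-diazoethan-1-one; 15 {[(5S)-5-[4-(benzyloxy)phenyl]-5-(triethylsilyloxy)pent-1-yn-1-yl]oxy}tri(propan-2-yl)silane
Product: 20 2-[4-(benzyloxy)phenyl]-3-bromo-5-[(3S)-3-[4-(benzyloxy)phenyl]-3-(triethylsilyloxy)propyl]-6-(triisopropylsilyloxy)-1-benzofuran-4-ol, via furylketene 16 (not isolated), via cyclobutenone 17 (not isolated), via dienylketene 18 (not isolated), via cyclohexadienone 19 (not isolated)
Conditions: hν (440 nm LEDs), ClCH2CH2Cl, 25 °C (5 in slight excess); then 80 °C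
Reagents that add atoms: none
Why: Visible light should be absorbed only by the diazo ketone, which loses N2 and undergoes Wolff rearrangement (furyl shift, joining C6' to C7') to furylketene 16; the alkyne carbon β to the siloxy oxygen then attacks the ketene carbonyl carbon in a [2+2] cycloaddition that forms C4a'–C8a' and C5'–C6' and gives cyclobutenone 17. On heating, 17 opens by 4π electrocyclic cleavage of its C8a'–C6' bond to dienylketene 18, and the isomer with the furyl group cis to the ketene closes ring A' by a thermal disrotatory 6π electrocyclisation that uses the furan C2=C3 bond and forms C8a'–C8'; dienone 19 tautomerises to the phenol. This is the photochemical (Wolff) variant of the Danheiser benzannulation, which is established for heteroaryl diazo ketones and siloxyalkynes. No stereocentre is created, and the silyl-protected carbinol centre is remote and untouched. The step needs regiocontrol in the [2+2], secured by the oxygen-induced polarisation of the siloxyalkyne, and site control in the ring closure, secured because the ketene sits on furan C2 and only C3 is adjacent and free. Irradiating at 25 °C before heating keeps the ketene away from the product phenol, and light of this wavelength should leave the C–Br bond intact.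

Step 9
Reactants: 20 2-[4-(benzyloxy)phenyl]-3-bromo-5-[(3S)-3-[4-(benzyloxy)phenyl]-3-(triethylsilyloxy)propyl]-6-(triisopropylsilyloxy)-1-benzofuran-4-ol
Product: 21 2-[4-(benzyloxy)phenyl]-3-bromo-5-[(3S)-3-[4-(benzyloxy)phenyl]-3-hydroxypropyl]-6-(triisopropylsilyloxy)-1-benzofuran-4-ol
Conditions: HF·pyridine, pyridine, THF, 0 °C
Reagents that add atoms: none
Why: Buffered acidic fluoride should cleave the alkyl triethylsilyl ether far faster than the hindered aryl triisopropylsilyl ether (chemoselective desilylation) and is too weak an acid to ionise the benzylic alcohol.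

Step 10
Reactants: 21 2-[4-(benzyloxy)phenyl]-3-bromo-5-[(3S)-3-[4-(benzyloxy)phenyl]-3-hydroxypropyl]-6-(triisopropylsilyloxy)-1-benzofuran-4-ol
Product: 22 (2R)-2,8-bis[4-(benzyloxy)phenyl]-9-bromo-5-(triisopropylsilyloxy)-3,4-dihydro-2H-furo[2,3-h]chromene
Conditions: PPh3, DIAD, toluene, 0 °C
Reagents that add atoms: none
Why: Mitsunobu etherification, in which the only free phenol (O–C8a') displaces the activated benzylic oxygen in a 6-exo-tet SN2 closure with inversion, turning the (S)-carbinol into the (2'R)-flavan, with toluene at 0 °C chosen to disfavour ionisation of the p-alkoxybenzylic centre.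

Step 11
Reactants: 22 (2R)-2,8-bis[4-(benzyloxy)phenyl]-9-bromo-5-(triisopropylsilyloxy)-3,4-dihydro-2H-furo[2,3-h]chromene
Product: 24 (2R)-5-(benzyloxy)-2,8-bis[4-(benzyloxy)phenyl]-9-bromo-3,4-dihydro-2H-furo[2,3-h]chromene, via phenoxide 23 (not isolated)
Conditions: n-Bu4NF (1.1 equiv), THF, 0 °C; then BnBr (1.5 equiv), 25 °C
Reagents that add atoms: benzyl bromide BrCc1ccccc1
Why: Fluoride cleaves the aryl silyl ether and the phenoxide is benzylated in the same flask (Williamson etherification), so that every phenol carries a group removable by one hydrogenolysis.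

Step 12
Reactants: 25 1,3,5-tris(benzyloxy)benzene
Product: 27 2,4,6-tris(benzyloxy)benzaldehyde, via iminium salt 26 (not isolated)
Conditions: POCl3, DMF, 0 → 25 °C; then H2O
Reagents that add atoms: N,N-dimethylformamide CN(C)C=O; water O
Why: Vilsmeier–Haack formylation of a symmetrical, strongly activated arene can give only this aldehyde.

Step 13
Reactants: 24 (2R)-5-(benzyloxy)-2,8-bis[4-(benzyloxy)phenyl]-9-bromo-3,4-dihydro-2H-furo[2,3-h]chromene; 27 2,4,6-tris(benzyloxy)benzaldehyde
Product: 29 [(2R)-5-(benzyloxy)-2,8-bis[4-(benzyloxy)phenyl]-3,4-dihydro-2H-furo[2,3-h]chromen-9-yl][2,4,6-tris(benzyloxy)phenyl]methanol (both carbinol epimers), via aryllithium 28 (not isolated)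
Conditions: n-BuLi (1.05 equiv), THF, −78 °C, 10 min; then 27, −78 → −40 °C; then NH4Cl (aq)
Reagents that add atoms: none
Why: Bromine–lithium exchange followed by addition to the aldehyde places the ring A carbon on C3 and nowhere else, since at −78 °C the 3-lithiobenzofuran should be trapped before it can ring-open, and the new carbinol centre, formed as both epimers, is erased in step 14.

Step 14
Reactants: 29 [(2R)-5-(benzyloxy)-2,8-bis[4-(benzyloxy)phenyl]-3,4-dihydro-2H-furo[2,3-h]chromen-9-yl][2,4,6-tris(benzyloxy)phenyl]methanol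
Product: 30 [(2R)-5-(benzyloxy)-2,8-bis[4-(benzyloxy)phenyl]-3,4-dihydro-2H-furo[2,3-h]chromen-9-yl][2,4,6-tris(benzyloxy)phenyl]methanone
Conditions: Dess–Martin periodinane, NaHCO3, CH2Cl2, 0 → 25 °C
Reagents that add atoms: none
Why: Dess–Martin oxidation should convert the diaryl carbinol into the ketone under buffered conditions that do not ionise this electron-rich benzhydrol.

Step 15
Reactants: 30 [(2R)-5-(benzyloxy)-2,8-bis[4-(benzyloxy)phenyl]-3,4-dihydro-2H-furo[2,3-h]chromen-9-yl][2,4,6-tris(benzyloxy)phenyl]methanone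
Product: 31 [(2R)-5-hydroxy-2,8-bis(4-hydroxyphenyl)-3,4-dihydro-2H-furo[2,3-h]chromen-9-yl](2,4,6-trihydroxyphenyl)methanone
Conditions: H2 (1 atm), Pd(OH)2/C, THF/MeOH, 25 °C
Reagents that add atoms: none
Why: Catalytic hydrogenolysis removes the six benzyl aryl ethers, while neutral conditions at 1 atm should spare the benzylic C2'–O bond of the flavan, the benzofuran and the hindered hydrogen-bonded ketone, and debenzylation is placed before ketal formation so that the benzylic ketal never meets palladium and hydrogen.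

Step 16
Reactants: 31 [(2R)-5-hydroxy-2,8-bis(4-hydroxyphenyl)-3,4-dihydro-2H-furo[2,3-h]chromen-9-yl](2,4,6-trihydroxyphenyl)methanone
Product: 32 (2S,3S,2'R)-target: 5,7-dihydroxy-2-(4-hydroxyphenyl)chroman-4-one joined through C2–O7' and C3–C8' to (2'R)-5'-hydroxy-2'-(4-hydroxyphenyl)flavan (cis-fused ketal)
Conditions: TsOH·H2O (10 mol%), THF, 25 °C, argon, dark; preparative HPLC (C18)
Reagents that add atoms: none
Why: Acid-catalysed intramolecular oxa-Michael addition of the chalcone-to-flavanone type (6-endo-trig), in which either of the two equivalent ortho-hydroxyls of ring A adds to C2, the β-carbon of the aroyl-activated C2=C3 bond, and the enol ketonises; relief of the crowding between the twisted aroyl group and the neighbouring pyran oxygen should favour the closed form, only the cis ring fusion is geometrically attainable on protonation of C3, so C2 and C3 arise as a linked pair, and since C2' is too remote to choose between the two cis-fused pairs the (2S,3S,2'R) ketal is expected alongside its (2R,3R,2'R) diastereomer and is isolated by preparative HPLC.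

Compound list
1 | 4,5-dibromofuran-2-carboxylic acid | OC(=O)c1cc(Br)c(Br)o1 | starting material
2 | [4-(benzyloxy)phenyl]boronic acid | OB(O)c1ccc(OCc2ccccc2)cc1 | starting material
3 | 5-[4-(benzyloxy)phenyl]-4-bromofuran-2-carboxylic acid | OC(=O)c1cc(Br)c(-c2ccc(OCc3ccccc3)cc2)o1 | intermediate
4 | 5-[4-(benzyloxy)phenyl]-4-bromofuran-2-carbonyl chloride (not isolated) | ClC(=O)c1cc(Br)c(-c2ccc(OCc3ccccc3)cc2)o1 | intermediate
5 | 1-{5-[4-(benzyloxy)phenyl]-4-bromofuran-2-yl}-2-diazoethan-1-one | [N-]=[N+]=CC(=O)c1cc(Br)c(-c2ccc(OCc3ccccc3)cc2)o1 | intermediate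
6 | pent-4-ynoic acid | OC(=O)CCC#C | starting material
7 | N-methoxy-N-methylpent-4-ynamide | CON(C)C(=O)CCC#C | intermediate
8 | 1-(benzyloxy)-4-bromobenzene | Brc1ccc(OCc2ccccc2)cc1 | starting material
9 | [4-(benzyloxy)phenyl]magnesium bromide (not isolated) | Br[Mg]c1ccc(OCc2ccccc2)cc1 | intermediate
10 | 1-[4-(benzyloxy)phenyl]pent-4-yn-1-one | O=C(CCC#C)c1ccc(OCc2ccccc2)cc1 | intermediate
11 | (1S)-1-[4-(benzyloxy)phenyl]pent-4-yn-1-ol | C#CCC[C@H](O)c1ccc(OCc2ccccc2)cc1 | intermediate
12 | {[(1S)-1-[4-(benzyloxy)phenyl]pent-4-yn-1-yl]oxy}triethylsilane | C#CCC[C@H](O[Si](CC)(CC)CC)c1ccc(OCc2ccccc2)cc1 | intermediate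
13 | lithium acetylide of 12 (not isolated) | [Li]C#CCC[C@H](O[Si](CC)(CC)CC)c1ccc(OCc2ccccc2)cc1 | intermediate
14 | lithium (5S)-5-[4-(benzyloxy)phenyl]-5-(triethylsilyloxy)pent-1-yn-1-olate (not isolated) | [Li]OC#CCC[C@H](O[Si](CC)(CC)CC)c1ccc(OCc2ccccc2)cc1 | intermediate
15 | {[(5S)-5-[4-(benzyloxy)phenyl]-5-(triethylsilyloxy)pent-1-yn-1-yl]oxy}tri(propan-2-yl)silane | CC(C)[Si](C(C)C)(C(C)C)OC#CCC[C@H](O[Si](CC)(CC)CC)c1ccc(OCc2ccccc2)cc1 | intermediate
16 | 2-{5-[4-(benzyloxy)phenyl]-4-bromofuran-2-yl}ethenone, the furylketene (not isolated) | O=C=Cc1cc(Br)c(-c2ccc(OCc3ccccc3)cc2)o1 | intermediate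
17 | 4-{5-[4-(benzyloxy)phenyl]-4-bromofuran-2-yl}-2-[(3S)-3-[4-(benzyloxy)phenyl]-3-(triethylsilyloxy)propyl]-3-(triisopropylsilyloxy)cyclobut-2-en-1-one, both C4 epimers (not isolated) | O=C1C(CC[C@H](O[Si](CC)(CC)CC)c2ccc(OCc3ccccc3)cc2)=C(O[Si](C(C)C)(C(C)C)C(C)C)C1c4cc(Br)c(-c5ccc(OCc6ccccc6)cc5)o4 | intermediate
18 | dienylketene from ring opening of 17, furyl cis to the ketene carbon (not isolated) | O=C=C(CC[C@H](O[Si](CC)(CC)CC)c1ccc(OCc2ccccc2)cc1)/C(O[Si](C(C)C)(C(C)C)C(C)C)=C\c3cc(Br)c(-c4ccc(OCc5ccccc5)cc4)o3 | intermediate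
19 | 2-[4-(benzyloxy)phenyl]-3-bromo-5-[(3S)-3-[4-(benzyloxy)phenyl]-3-(triethylsilyloxy)propyl]-6-(triisopropylsilyloxy)-1-benzofuran-4(3aH)-one (not isolated) | O=C1C(CC[C@H](O[Si](CC)(CC)CC)c2ccc(OCc3ccccc3)cc2)=C(O[Si](C(C)C)(C(C)C)C(C)C)C=C4OC(c5ccc(OCc6ccccc6)cc5)=C(Br)C14 | intermediate
20 | 2-[4-(benzyloxy)phenyl]-3-bromo-5-[(3S)-3-[4-(benzyloxy)phenyl]-3-(triethylsilyloxy)propyl]-6-(triisopropylsilyloxy)-1-benzofuran-4-ol | Oc1c(CC[C@H](O[Si](CC)(CC)CC)c2ccc(OCc3ccccc3)cc2)c(O[Si](C(C)C)(C(C)C)C(C)C)cc2oc(-c3ccc(OCc4ccccc4)cc3)c(Br)c12 | intermediate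
21 | 2-[4-(benzyloxy)phenyl]-3-bromo-5-[(3S)-3-[4-(benzyloxy)phenyl]-3-hydroxypropyl]-6-(triisopropylsilyloxy)-1-benzofuran-4-ol | Oc1c(CC[C@H](O)c2ccc(OCc3ccccc3)cc2)c(O[Si](C(C)C)(C(C)C)C(C)C)cc2oc(-c3ccc(OCc4ccccc4)cc3)c(Br)c12 | intermediate
22 | (2R)-2,8-bis[4-(benzyloxy)phenyl]-9-bromo-5-(triisopropylsilyloxy)-3,4-dihydro-2H-furo[2,3-h]chromene | Brc1c(-c2ccc(OCc3ccccc3)cc2)oc2cc(O[Si](C(C)C)(C(C)C)C(C)C)c3c(c12)O[C@@H](c1ccc(OCc4ccccc4)cc1)CC3 | intermediate
23 | tetrabutylammonium (2R)-2,8-bis[4-(benzyloxy)phenyl]-9-bromo-3,4-dihydro-2H-furo[2,3-h]chromen-5-olate (not isolated) | Brc1c(-c2ccc(OCc3ccccc3)cc2)oc2cc([O-])c3c(c12)O[C@@H](c1ccc(OCc4ccccc4)cc1)CC3.CCCC[N+](CCCC)(CCCC)CCCC | intermediate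
24 | (2R)-5-(benzyloxy)-2,8-bis[4-(benzyloxy)phenyl]-9-bromo-3,4-dihydro-2H-furo[2,3-h]chromene | Brc1c(-c2ccc(OCc3ccccc3)cc2)oc2cc(OCc3ccccc3)c3c(c12)O[C@@H](c1ccc(OCc4ccccc4)cc1)CC3 | intermediate
25 | 1,3,5-tris(benzyloxy)benzene | c1c(OCc2ccccc2)cc(OCc2ccccc2)cc1OCc1ccccc1 | starting material
26 | N-methyl-N-{[2,4,6-tris(benzyloxy)phenyl]methylidene}methanaminium chloride (not isolated) | C[N+](C)=Cc1c(OCc2ccccc2)cc(OCc2ccccc2)cc1OCc1ccccc1.[Cl-] | intermediate
27 | 2,4,6-tris(benzyloxy)benzaldehyde | O=Cc1c(OCc2ccccc2)cc(OCc2ccccc2)cc1OCc1ccccc1 | intermediate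
28 | 9-lithio derivative of 24 (not isolated) | [Li]c1c(-c2ccc(OCc3ccccc3)cc2)oc2cc(OCc3ccccc3)c3c(c12)O[C@@H](c1ccc(OCc4ccccc4)cc1)CC3 | intermediate
29 | [(2R)-5-(benzyloxy)-2,8-bis[4-(benzyloxy)phenyl]-3,4-dihydro-2H-furo[2,3-h]chromen-9-yl][2,4,6-tris(benzyloxy)phenyl]methanol, both carbinol epimers | OC(c1c(OCc2ccccc2)cc(OCc2ccccc2)cc1OCc1ccccc1)c1c(-c2ccc(OCc3ccccc3)cc2)oc2cc(OCc3ccccc3)c3c(c12)O[C@@H](c1ccc(OCc4ccccc4)cc1)CC3 | intermediate
30 | [(2R)-5-(benzyloxy)-2,8-bis[4-(benzyloxy)phenyl]-3,4-dihydro-2H-furo[2,3-h]chromen-9-yl][2,4,6-tris(benzyloxy)phenyl]methanone | O=C(c1c(OCc2ccccc2)cc(OCc2ccccc2)cc1OCc1ccccc1)c1c(-c2ccc(OCc3ccccc3)cc2)oc2cc(OCc3ccccc3)c3c(c12)O[C@@H](c1ccc(OCc4ccccc4)cc1)CC3 | intermediate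
31 | [(2R)-5-hydroxy-2,8-bis(4-hydroxyphenyl)-3,4-dihydro-2H-furo[2,3-h]chromen-9-yl](2,4,6-trihydroxyphenyl)methanone | O=C(c1c(O)cc(O)cc1O)c1c(-c2ccc(O)cc2)oc2cc(O)c3c(c12)O[C@@H](c1ccc(O)cc1)CC3 | intermediate
32 | (2S,3S,2'R)-target, cis-fused ketal (CNP0179743.1) | O=C1c2c(O)cc(O)cc2O[C@@]2(c3ccc(O)cc3)Oc3cc(O)c4c(c3[C@@H]12)O[C@@H](c1ccc(O)cc1)CC4 | target

Total step count: 16. Longest linear sequence: 13 steps (from 6 through steps 3–7, 8–11 and 13–16).

Steps most likely to fail

Step 16. The closure is an equilibration among isomers, and the position of that equilibrium is not known. The ketal may be only a minor partner of the aromatic aroylbenzofuran 31. Prolonged acid may also drain it, by loss of O7' in place of O1, into the isomeric 3-arylflavone, so the reaction has to be followed and stopped at the highest ketal content. The closure also has no facial bias, so part of the material ends up as the other cis-fused diastereomer. The fallback sets out from 31 and comes back at 32. It replaces the ground-state equilibration by a photochemical, kinetically controlled isomerisation (365 nm, degassed MeCN, 25 °C). Excited-state proton transfer from the ortho-hydroxyl to the carbonyl gives the ortho-quinone-methide enol, which closes by oxa-6π electrocyclisation across C2=C3 and ketonises, as in the photocyclisation of 2'-hydroxychalcones to flavanones. The ketal absorbs little at this wavelength and can therefore build up beyond its dark equilibrium share. This fallback makes no new compound.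

Step 8. The photochemical stage may lose the ketene to dimerisation or to acylation of phenols, or suffer secondary photoreactions such as C–Br cleavage, before the cyclobutenone has formed. The fallback sets out from 5 and comes back at 17, from which heating gives 20 as in step 8. It makes the same ketene without light. A silver-catalysed Wolff rearrangement (PhCO2Ag, Et3N, dioxane/H2O) gives 2-{5-[4-(benzyloxy)phenyl]-4-bromofuran-2-yl}acetic acid F1. Oxalyl chloride converts it into 2-{5-[4-(benzyloxy)phenyl]-4-bromofuran-2-yl}acetyl chloride F2. Slow addition of Et3N to F2 in the presence of 15 at 0–25 °C releases ketene 16 by dehydrochlorination, and 16 is trapped in the [2+2] cycloaddition.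

Step 10. The p-alkoxybenzylic oxyphosphonium intermediate may ionise instead of undergoing direct displacement, which would erode the enantiomeric purity at C2' or lead to elimination. The fallback sets out from 21 and comes back at 22, and sets C2' by catalyst control in place of inversion. MnO2 in CH2Cl2 oxidises the benzylic alcohol to 1-[4-(benzyloxy)phenyl]-3-{2-[4-(benzyloxy)phenyl]-3-bromo-4-hydroxy-6-(triisopropylsilyloxy)-1-benzofuran-5-yl}propan-1-one F3. TsOH with 4 Å molecular sieves in toluene closes and dehydrates this keto phenol to 2,8-bis[4-(benzyloxy)phenyl]-9-bromo-5-(triisopropylsilyloxy)-4H-furo[2,3-h]chromene F4. Asymmetric hydrogenation of the enol ether double bond (H2, [Ir(cod)(t-Bu-PHOX)][B(C6H3(CF3)2)4], CH2Cl2), with the ligand enantiomer that delivers the (2'R) product, gives 22.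

Further compounds
F0 | step 16 | none | none
F1 | step 8 | 2-{5-[4-(benzyloxy)phenyl]-4-bromofuran-2-yl}acetic acid | OC(=O)Cc1cc(Br)c(-c2ccc(OCc3ccccc3)cc2)o1
F2 | step 8 | 2-{5-[4-(benzyloxy)phenyl]-4-bromofuran-2-yl}acetyl chloride | ClC(=O)Cc1cc(Br)c(-c2ccc(OCc3ccccc3)cc2)o1
F3 | step 10 | 1-[4-(benzyloxy)phenyl]-3-{2-[4-(benzyloxy)phenyl]-3-bromo-4-hydroxy-6-(triisopropylsilyloxy)-1-benzofuran-5-yl}propan-1-one | Oc1c(CCC(=O)c2ccc(OCc3ccccc3)cc2)c(O[Si](C(C)C)(C(C)C)C(C)C)cc2oc(-c3ccc(OCc4ccccc4)cc3)c(Br)c12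
F4 | step 10 | 2,8-bis[4-(benzyloxy)phenyl]-9-bromo-5-(triisopropylsilyloxy)-4H-furo[2,3-h]chromene | Brc1c(-c2ccc(OCc3ccccc3)cc2)oc2cc(O[Si](C(C)C)(C(C)C)C(C)C)c3c(c12)OC(c1ccc(OCc4ccccc4)cc1)=CC3
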